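The cyclohexane ring (C1, C5, C6, C7, C8, C10; other locants below) is treated as a [4+2] adduct. C1, the quaternary carbon bearing the aryl ether oxygen, and C10 (CHCH3) derive from a Z aryl enol ether; C5 (ring-fusion CH) and C8 (CH2) are the termini of a butadienyl group on C4. Because the C1–O and C4–C9′ bonds tie both partners to the arene, the precursor is an eight-membered benzoxocine. One thermal intramolecular Diels–Alder reaction across that ring closes the cyclopentane and the cyclohexene, leaves the oxepane and sets C1, C5 and C10. The C6=C7 alkene then receives the dimethylcyclopropane; formyl groups come last.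

Key step: step 9

Locants used for all compounds (terpenoid part of the target): C1 quaternary carbon bearing the aryl ether oxygen; C2 and C3 the cyclopentane CH2 groups; C4 quaternary carbon bearing CH3; C5 ring-fusion CH; C6 and C7 cyclopropane CH (C6 next to C5); C8 ring CH2; C10 CH(CH3); C11 C(CH3)2; C9′ benzylic CH carrying the isobutyl group.

Assumption: in step 1 the ferrocenyl diphosphine named, or its enantiomer, is used, whichever delivers the 4R lactone; the sense of induction has to be established on this substrate. Allyltributylphosphonium bromide is taken as commercial.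

Step 1
Reactants: 1 5,7-dimethoxycoumarin; 2 isobutylmagnesium bromide
Product: 3 (4R)-5,7-dimethoxy-4-(2-methylpropyl)chroman-2-one
Conditions: CuBr·SMe2 (5 mol %), (R)-1-[(Sp)-2-(diphenylphosphino)ferrocenyl]ethyldicyclohexylphosphine (6 mol %), CH2Cl2, −75 °C; then 1 M HCl
Reagents that add atoms: isobutylmagnesium bromide, CC(C)C[Mg]Br
Why: Copper-catalysed asymmetric conjugate addition of a Grignard reagent to a coumarin, in which the chiral diphosphine on copper differentiates the faces of C4 of the lactone and so sets C9′.

Step 2
Reactants: 3 (4R)-5,7-dimethoxy-4-(2-methylpropyl)chroman-2-one; 4 iodomethane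
Product: 6 (3R,4R)-5,7-dimethoxy-3-methyl-4-(2-methylpropyl)chroman-2-one, via lithium enolate 5 (not isolated)
Conditions: LiN(SiMe3)2, THF, −78 °C; MeI, −78 → −20 °C
Reagents that add atoms: iodomethane, CI
Why: Lactone enolate alkylation, expected anti to the 4-isobutyl group (trans product); this centre is enolised again in step 3, so only clean mono-methylation matters.

Step 3
Reactants: 6 (3R,4R)-5,7-dimethoxy-3-methyl-4-(2-methylpropyl)chroman-2-one; 7 tert-butyl acrylate
Product: 9 tert-butyl 3-[(3R,4S)-5,7-dimethoxy-3-methyl-4-(2-methylpropyl)-2-oxochroman-3-yl]propanoate, via lithium enolate 8 (not isolated)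
Conditions: LiN(SiMe3)2, THF, −78 °C; tert-butyl acrylate, −78 °C; then AcOH
Reagents that add atoms: tert-butyl acrylate, C=CC(=O)OC(C)(C)C
Why: Michael addition of a tetrasubstituted lactone enolate; the acrylate should approach the face opposite the 4-isobutyl group, which the peri 5-methoxy group holds pseudo-axial, so the chain ends trans and the methyl group cis to isobutyl, the C4 configuration of the target.

Step 4
Reactants: 9 tert-butyl 3-[(3R,4S)-5,7-dimethoxy-3-methyl-4-(2-methylpropyl)-2-oxochroman-3-yl]propanoate
Product: 10 tert-butyl 3-[(3R,4S)-2-hydroxy-5,7-dimethoxy-3-methyl-4-(2-methylpropyl)chroman-3-yl]propanoate (lactol; both anomers)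
Conditions: iBu2AlH (1.1 equiv), toluene, −78 °C; aq KNaC4H4O6
Reagents that add atoms: none
Why: Partial reduction of the activated aryl lactone to the lactol at −78 °C, where the aluminium hemiacetal is stable and the hindered, less electrophilic tert-butyl ester should not react.

Step 5
Reactants: 10 lactol; 11 allyltributylphosphonium bromide
Product: 12 tert-butyl (4S,5E)-4-[(1R)-1-(2-hydroxy-4,6-dimethoxyphenyl)-3-methylbutyl]-4-methylocta-5,7-dienoate
Conditions: allylPBu3Br (3 equiv), KOtBu (3 equiv), THF, −78 → 23 °C; aq NH4Cl
Reagents that add atoms: allyltributylphosphonium bromide, C=CC[P+](CCCC)(CCCC)CCCC.[Br-]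
Why: Wittig olefination of the lactol through its open hydroxy aldehyde form; allylic trialkylphosphonium ylides are E-selective, which should give the (E)-1-substituted butadiene that can reach the s-cis conformation.

Step 6
Reactants: 12 tert-butyl (4S,5E)-4-[(1R)-1-(2-hydroxy-4,6-dimethoxyphenyl)-3-methylbutyl]-4-methylocta-5,7-dienoate
Product: 14 (4S,5E)-4-[(1R)-1-(2-hydroxy-4,6-dimethoxyphenyl)-3-methylbutyl]-4-methylocta-5,7-dienoic acid, via bis(trimethylsilyl) derivative 13 (not isolated)
Conditions: TMSOTf, 2,6-lutidine, CH2Cl2, 0 → 23 °C; then K2CO3, MeOH–H2O; citric acid to pH 4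
Reagents that add atoms: none
Why: Silyl triflate-mediated cleavage of a tert-butyl ester (loss of isobutene from the O-silylated ester) under buffered conditions that should spare the diene and the electron-rich arene, followed by mild basic removal of both trimethylsilyl groups.

Step 7
Reactants: 14 (4S,5E)-4-[(1R)-1-(2-hydroxy-4,6-dimethoxyphenyl)-3-methylbutyl]-4-methylocta-5,7-dienoic acid
Product: 16 (5S,6R)-5-[(1E)-buta-1,3-dien-1-yl]-7,9-dimethoxy-5-methyl-6-(2-methylpropyl)-3,4,5,6-tetrahydro-2H-1-benzoxocin-2-one, via mixed anhydride 15 (not isolated)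
Conditions: 2-methyl-6-nitrobenzoic anhydride, DMAP, Et3N, CH2Cl2 (2 mM, slow addition), 23 °C
Reagents that add atoms: none
Why: Shiina macrolactonisation through a mixed anhydride; the benzo unit and the quaternary C4 (gem-dialkyl effect) should bias the seco acid towards the eight-membered ring, and slow addition keeps oligomerisation down.

Step 8
Reactants: 16 benzoxocinone; 17 1,1-dibromoethane
Product: 18 (2Z,5S,6R)-5-[(1E)-buta-1,3-dien-1-yl]-2-ethylidene-7,9-dimethoxy-5-methyl-6-(2-methylpropyl)-3,4,5,6-tetrahydro-2H-1-benzoxocine
Conditions: CH3CHBr2, TiCl4, Zn, PbCl2 (cat.), TMEDA, THF, 0 → 23 °C; aq K2CO3, Et3N work-up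
Reagents that add atoms: 1,1-dibromoethane, CC(Br)Br
Why: Takai–Utimoto alkylidenation of an ester carbonyl, which is regiospecific for the C1=C10 enol ether and should place the new methyl group cis to the ring oxygen (Z), the geometry that later defines C10.

Step 9
Reactants: 18 benzoxocine Z enol ether
Product: 19 cycloadduct: the target skeleton with C6=C7 in place of the cyclopropane, both phenols as methyl ethers, no formyl groups
Conditions: toluene (5 mM), BHT, solid K2CO3, sealed tube, 200 °C
Reagents that add atoms: none
Why: A thermal, concerted but asynchronous [4π+2π] cycloaddition joins the diene termini C5 and C8 to the enol ether carbons C1 and C10. The closest known reaction type is the type 1 intramolecular Diels–Alder reaction of a 1,3,8-nonatriene with an enol ether dienophile, run here transannularly across a medium ring. The cyclopentane closes through the C5–C1 bond as a five-membered ring spanned by the C2–C3 tether, the cyclohexene is the [4+2] ring itself, and the oxepane is what is left of the benzoxocine once C5 bridges C1 and C4. C1 is fixed by the ring, since its oxygen and C9′ on C4 are held in one ring and must end cis on the cyclopentane; C10 follows from the Z enol ether by suprafacial addition; C5 follows from the cis-fused transition state, because the trans mode would push C6 and C7 under the benzo bridge. The step needs fused rather than bridged regiochemistry, which the short tether enforces, and reactivity from an unactivated diene and an electron-rich dienophile, which intramolecularity and 200 °C should supply. Solid K2CO3 and BHT protect the acid-labile enol ether and the diene during heating.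

Step 10
Reactants: 19 cycloadduct; 20 bromoform
Product: 21 11,11-dibromocyclopropane: dibromocarbene adduct of 19 at C6=C7
Conditions: CHBr3, 50% aq NaOH, BnEt3NCl (cat.), CH2Cl2, 23 °C
Reagents that add atoms: bromoform, BrC(Br)Br
Why: Dibromocarbene [2+1] addition under phase-transfer conditions; the carbene should attack the cyclohexene face anti to the allylic quaternary C4 and its methyl group (the convex face carrying H-5), which gives the cis-fused cyclopropane with the C6 and C7 configuration of the target.

Step 11
Reactants: 21 dibromocyclopropane; 22 methyllithium (converted into Me2CuLi with CuI); 4 iodomethane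
Product: 24 dimethylcyclopropane: the target as its di-O-methyl ether lacking both formyl groups, via cyclopropylcopper species 23 (not isolated)
Conditions: Me2CuLi (from MeLi, CuI), Et2O, −20 → 0 °C; then MeI, 0 → 23 °C
Reagents that add atoms: methyllithium (as lithium dimethylcuprate), C[Li]; iodomethane, CI
Why: Corey–Posner type gem-dimethylation of a 1,1-dibromocyclopropane (cuprate exchange and methyl transfer, then alkylation of the cyclopropylcopper species); C6 and C7 are not touched, so their configuration is kept.

Step 12
Reactants: 24 dimethylcyclopropane; 25 dichloromethyl methyl ether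
Product: 27 target di-O-methyl ether (both formyl groups in place), via bis[chloro(methoxy)methyl]arene 26 (not isolated)
Conditions: Cl2CHOMe, TiCl4, CH2Cl2, −78 → 0 °C; then ice–water
Reagents that add atoms: dichloromethyl methyl ether, ClC(Cl)OC; water, O
Why: Rieche formylation; the two remaining aromatic positions are each flanked by two oxygen substituents and are the only nucleophilic sites, and low temperature should spare the tertiary aryl ether and the cyclopropane.

Step 13
Reactants: 27 target di-O-methyl ether
Product: 28 CNP0202714.1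
Conditions: NaSEt, DMF, 110 °C; then 1 M HCl
Reagents that add atoms: none
Why: SN2 demethylation by a thiolate, which is fast for methoxy groups ortho or para to formyl groups and cannot attack the tertiary alkyl aryl ether; acidification returns the hydrogen-bonded diformyl phenol.

Compound list

1 | 5,7-dimethoxy-2H-chromen-2-one (5,7-dimethoxycoumarin) | COc1cc(OC)c2C=CC(=O)Oc2c1 | starting material
2 | isobutylmagnesium bromide | CC(C)C[Mg]Br | starting material
3 | (4R)-5,7-dimethoxy-4-(2-methylpropyl)chroman-2-one | CC(C)C[C@@H]1CC(=O)Oc2cc(OC)cc(OC)c12 | intermediate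
4 | iodomethane | CI | starting material
5 | lithium enolate of 3 (not isolated) | CC(C)C[C@@H]1C=C(O[Li])Oc2cc(OC)cc(OC)c12 | intermediate
6 | (3R,4R)-5,7-dimethoxy-3-methyl-4-(2-methylpropyl)chroman-2-one (methyl trans to isobutyl) | CC(C)C[C@@H]1[C@@H](C)C(=O)Oc2cc(OC)cc(OC)c12 | intermediate
7 | tert-butyl acrylate | C=CC(=O)OC(C)(C)C | starting material
8 | lithium enolate of 6 (not isolated) | CC(C)C[C@@H]1C(C)=C(O[Li])Oc2cc(OC)cc(OC)c12 | intermediate
9 | tert-butyl 3-[(3R,4S)-5,7-dimethoxy-3-methyl-4-(2-methylpropyl)-2-oxochroman-3-yl]propanoate (methyl cis to isobutyl) | CC(C)C[C@@H]1[C@@](C)(CCC(=O)OC(C)(C)C)C(=O)Oc2cc(OC)cc(OC)c12 | intermediate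
10 | tert-butyl 3-[(3R,4S)-2-hydroxy-5,7-dimethoxy-3-methyl-4-(2-methylpropyl)chroman-3-yl]propanoate (lactol, both anomers) | CC(C)C[C@@H]1[C@@](C)(CCC(=O)OC(C)(C)C)C(O)Oc2cc(OC)cc(OC)c12 | intermediate
11 | allyltributylphosphonium bromide | C=CC[P+](CCCC)(CCCC)CCCC.[Br-] | starting material
12 | tert-butyl (4S,5E)-4-[(1R)-1-(2-hydroxy-4,6-dimethoxyphenyl)-3-methylbutyl]-4-methylocta-5,7-dienoate | CC(C)C[C@@H](c1c(O)cc(OC)cc1OC)[C@@](C)(CCC(=O)OC(C)(C)C)/C=C/C=C | intermediate
13 | trimethylsilyl ester and aryl trimethylsilyl ether of 14 (not isolated) | CC(C)C[C@@H](c1c(O[Si](C)(C)C)cc(OC)cc1OC)[C@@](C)(CCC(=O)O[Si](C)(C)C)/C=C/C=C | intermediate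
14 | (4S,5E)-4-[(1R)-1-(2-hydroxy-4,6-dimethoxyphenyl)-3-methylbutyl]-4-methylocta-5,7-dienoic acid | CC(C)C[C@@H](c1c(O)cc(OC)cc1OC)[C@@](C)(CCC(=O)O)/C=C/C=C | intermediate
15 | mixed anhydride of 14 with 2-methyl-6-nitrobenzoic acid (not isolated) | CC(C)C[C@@H](c1c(O)cc(OC)cc1OC)[C@@](C)(CCC(=O)OC(=O)c1c(C)cccc1[N+](=O)[O-])/C=C/C=C | intermediate
16 | (5S,6R)-5-[(1E)-buta-1,3-dien-1-yl]-7,9-dimethoxy-5-methyl-6-(2-methylpropyl)-3,4,5,6-tetrahydro-2H-1-benzoxocin-2-one | CC(C)C[C@H]1c2c(OC)cc(OC)cc2OC(=O)CC[C@@]1(C)/C=C/C=C | intermediate
17 | 1,1-dibromoethane | CC(Br)Br | starting material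
18 | (2Z,5S,6R)-5-[(1E)-buta-1,3-dien-1-yl]-2-ethylidene-7,9-dimethoxy-5-methyl-6-(2-methylpropyl)-3,4,5,6-tetrahydro-2H-1-benzoxocine | CC(C)C[C@H]1c2c(OC)cc(OC)cc2O/C(=C\C)CC[C@@]1(C)/C=C/C=C | intermediate
19 | Diels–Alder adduct: target skeleton with a C6=C7 double bond in place of the cyclopropane, both phenols as methyl ethers, no formyl groups; O on C1, H on C5 and CH3 on C10 on one face of the cyclohexene, C2 and C4 on the other; 4-CH3 cis to C6 | CC(C)C[C@H]1c2c(OC)cc(OC)cc2O[C@]23CC[C@@]1(C)[C@H]2C=CC[C@@H]3C | intermediate
20 | bromoform | BrC(Br)Br | starting material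
21 | 11,11-dibromocyclopropane from 19, cyclopropane on the cyclohexane face that carries O-1, H-5 and 10-CH3 | CC(C)C[C@H]1c2c(OC)cc(OC)cc2O[C@]23CC[C@@]1(C)[C@H]2[C@H]1[C@@H](C[C@@H]3C)C1(Br)Br | intermediate
22 | methyllithium | C[Li] | starting material
23 | (11-methylcyclopropyl)copper species from 21, configuration at C11 not defined (not isolated) | CC(C)C[C@H]1c2c(OC)cc(OC)cc2O[C@]23CC[C@@]1(C)[C@H]2[C@H]1[C@@H](C[C@@H]3C)C1(C)[Cu] | intermediate
24 | 11,11-dimethylcyclopropane: target as its di-O-methyl ether lacking both formyl groups | CC(C)C[C@H]1c2c(OC)cc(OC)cc2O[C@]23CC[C@@]1(C)[C@H]2[C@H]1[C@@H](C[C@@H]3C)C1(C)C | intermediate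
25 | dichloromethyl methyl ether | ClC(Cl)OC | starting material
26 | bis[chloro(methoxy)methyl]arene from 24 (not isolated) | CC(C)C[C@H]1c2c(OC)c(C(Cl)OC)c(OC)c(C(Cl)OC)c2O[C@]23CC[C@@]1(C)[C@H]2[C@H]1[C@@H](C[C@@H]3C)C1(C)C | intermediate
27 | target di-O-methyl ether (both formyl groups present) | CC(C)C[C@H]1c2c(OC)c(C=O)c(OC)c(C=O)c2O[C@]23CC[C@@]1(C)[C@H]2[C@H]1[C@@H](C[C@@H]3C)C1(C)C | intermediate
28 | CNP0202714.1 | CC(C)C[C@H]1c2c(O)c(C=O)c(O)c(C=O)c2O[C@]23CC[C@@]1(C)[C@H]2[C@H]1[C@@H](C[C@@H]3C)C1(C)C | target

Total step count: 13. Longest linear sequence: 13 steps (fully linear from 1).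

Steps most likely to fail

Step 9. The enol ether and the diene are electronically mismatched, so the cycloaddition may be so slow that enol ether E/Z isomerisation (which would invert C10) or hydrogen shifts in the diene take over. The fallback changes the activation mode from a thermal pericyclic reaction to a stepwise cation-radical [4+2]. One-electron oxidation of the aryl enol ether ((4-BrC6H4)3N·SbCl6, 10 mol %, 2,6-di-tert-butylpyridine, CH2Cl2, 0 °C; or [Ru(bpz)3](PF6)2 under visible light and air) makes it the electron-poor partner, and the same two bonds form in one operation. It sets out from 18 and comes back at 19; it makes no compound that the route does not already hold (F0).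

Step 7. Intermolecular acylation (diolide and oligomers) may outrun closure of the eight-membered ring. The fallback gives up the benzoxocine and runs the same [4+2] on an open chain, closing the oxepane afterwards. It sets out from acid 14 and comes back at 19. TBSCl and imidazole in DMF convert 14 into the bis(tert-butyldimethylsilyl) derivative F1 (silyl ester plus aryl silyl ether). Takai–Utimoto ethylidenation of the silyl ester, as in step 8, should give the Z silyl enol ether F2. Heating as in step 9 should give the open-chain cycloadduct F3; here facial selectivity rests on C4 alone (ring formed cis to the 4-CH3, away from the bulky CH(iBu)Ar group). Bu4NF frees the phenol tertiary alcohol F4. Catalytic TfOH in CH2Cl2 at −20 °C ionises the tertiary alcohol at C1, and the phenol, held on the same face by C4, closes the oxepane to 19.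

Step 1. The peri 5-methoxy group shields C4 of the lactone and the two methoxy groups make the coumarin a poor acceptor, so 1,2-addition of the Grignard reagent, low catalyst turnover or poor facial discrimination may result. The fallback makes the C4–carbon bond by condensation and the stereocentre by hydride delivery. Because step 1 is the first step, there is no numbered compound to set out from: commercial 3,5-dimethoxyphenol and ethyl 5-methyl-3-oxohexanoate take the place of 1 and 2. Pechmann condensation in MeSO3H should give 5,7-dimethoxy-4-(2-methylpropyl)coumarin F5. Copper hydride conjugate reduction (Cu(OAc)2·H2O, (R)- or (S)-DTBM-SEGPHOS, (EtO)2MeSiH, tBuOH, toluene, 23 °C) then sets the 4R centre and comes back at 3.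

Further compounds

F0 | step 9 | none | none
F1 | step 7 | tert-butyldimethylsilyl (4S,5E)-4-[(1R)-1-[2-(tert-butyldimethylsilyloxy)-4,6-dimethoxyphenyl]-3-methylbutyl]-4-methylocta-5,7-dienoate | CC(C)C[C@@H](c1c(O[Si](C)(C)C(C)(C)C)cc(OC)cc1OC)[C@@](C)(CCC(=O)O[Si](C)(C)C(C)(C)C)/C=C/C=C
F2 | step 7 | Z tert-butyldimethylsilyl enol ether triene (C1=C10 silyl enol ether, E diene on C4, aryl silyl ether) | CC(C)C[C@@H](c1c(O[Si](C)(C)C(C)(C)C)cc(OC)cc1OC)[C@@](C)(CC/C(O[Si](C)(C)C(C)(C)C)=C/C)/C=C/C=C
F3 | step 7 | open-chain cycloadduct: cis-fused hydrindene with tertiary silyl ether at C1 (cis to H-5 and 10-CH3), aryl silyl ether | CC(C)C[C@@H](c1c(O[Si](C)(C)C(C)(C)C)cc(OC)cc1OC)[C@@]1(C)CC[C@@]2(O[Si](C)(C)C(C)(C)C)[C@@H]1C=CC[C@@H]2C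
F4 | step 7 | phenol tertiary alcohol from F3 | CC(C)C[C@@H](c1c(O)cc(OC)cc1OC)[C@@]1(C)CC[C@@]2(O)[C@@H]1C=CC[C@@H]2C
F5 | step 1 | 5,7-dimethoxy-4-(2-methylpropyl)-2H-chromen-2-one | CC(C)CC1=CC(=O)Oc2cc(OC)cc(OC)c12
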